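Substrate is conserved: whatever leaves it stands in target or in side product, and each side product carries one substrate and one target. So your next charge can be reckoned from a ratio, the loss of target against its making. If enzyme makes target at a·substrate and target is lost at k·substrate·target, and both steps follow the first power of substrate, then substrate cancels from that ratio. Target's share of each new portion of converted substrate is (c − target)/(c + target), where c = a/k. I call c the balance level, a selectivity factor in concentration units.

| flask | substrate | enzyme | remark | time |
|---|---|---|---|---|
| Monday's | 20 mM | 4 µM | run made earlier |  |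
| Wednesday's | 20 mM | 2 µM | run made earlier |  |
| Saturday's | 20 mM | 8 µM | run made earlier |  |
| Friday's | 30 mM | 4 µM | run made earlier |  |
| amber | 20 mM | 4.0 µM | one stirred flow tank at steady state, fed with the mixture as stated, mean residence time 20 h |  |
| teal | 20 mM (fed, over 16.0 h) | 4.0 µM | all but substrate at the start; substrate goes in evenly over 16.0 h, the run ends at 20 h | 20 h |
| violet | 20 mM | 4.0 µM | a closed flask charged with all of it at once and left for 20 h | 20 h |

- Monday's (time / h: target / %, side product / %, substrate / %): 0.667: 37.5, 4.5, 56.8; 2.00: 65.2, 22.7, 11.4; 3.00: 71.0, 25.7, 3.0; 5.00: 72.5, 25.7, 0.5; 8.00: 73.5, 26.0, 0.2; 10.0: 74.1, 26.9, 0.9; 12.0: 71.6, 27.8, 0.4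
- Wednesday's (time / h: target / %, side product / %, substrate / %): 0.833: 23.8, 6.6, 71.4; 2.50: 47.5, 27.2, 24.9; 5.00: 58.3, 38.1, 4.4; 6.00: 58.8, 37.6, 2.3; 10.0: 61.4, 40.9, 0; 12.0: 61.4, 41.0, 0.9; 15.0: 60.9, 41.0, 0.8
- Saturday's (time / h: target / %, side product / %, substrate / %): 2.50: 82.5, 17.7, 1.6; 5.00: 82.8, 16.6, 0.1; 6.00: 83.6, 19.3, 0.8; 10.0: 84.6, 17.0, 1.4; 12.0: 81.3, 16.5, 0; 15.0: 83.5, 17.6, 0.1
- Friday's (time / h: target / %, side product / %, substrate / %): 1.33: 41.9, 19.6, 38.6; 2.50: 51.7, 34.6, 12.5; 5.00: 57.4, 41.6, 2.8; 8.00: 58.4, 41.1, 0; 15.0: 56.5, 41.0, 1.1

(standard deviation of a reading: 1 percentage point)

1. the set-up with the highest share of target in all that became target or side product, at the outlet or at the end ("none" if the first two lie within 2 percentage points) (amber / teal / violet / none)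
2. share of target in all that became target or side product, at the outlet or at the end, amber
3. share of target in all that became target or side product, at the outlet or at the end, teal
4. share of target in all that became target or side product, at the outlet or at the end, violet

- a species is counted by the substrate in it: one side product counts as two
- the stated concentrations are those of everything mixed, before any reaction; amounts are the same in each set-up
- the feed brings no volume worth counting
- the earlier runs were made in a closed, stirred flask

Read the plateaus. Monday's late readings average 14.6 mM target and 5.32 mM side product, the latter counted by the substrate in it. Taking the mean target in a closed flask as roughly half its end value, Monday's balance level, the target concentration at which loss equals making, reads about 47.3 mM. The same reading gives 24.4 mM for Wednesday's 2 µM enzyme, so the level is lower with less enzyme.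

My reckoning holds c at Monday's value. Violet repeats Monday at 73.3%. Teal follows the same path of target against converted substrate, however slowly it is fed, so it also gets 73.3%. Amber holds its outlet target throughout, which gives 59.7%. I would therefore answer none and keep charging at once, since on this reckoning teal's dosing gains nothing over violet. The forecast differs, giving 68% for amber, 79% for teal and 73.3% for violet, with best teal, on the ground that teal keeps substrate low while target “builds gradually”.

The flask gives 57.0% for amber, 62.5% for teal and 73.1% for violet, so the best is violet.

    substrate + target → side product (k = 0.315 L mol⁻¹ min⁻¹)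
    2 enzyme → spent catalyst (k = 475 L mol⁻¹ min⁻¹)
    substrate + enzyme → target + enzyme, rate k3*[substrate]*[enzyme]/(1 + ([substrate]/Km3) + ([target]/Kp3)) (3.08 mM, 7.95 mM, k = 22500 L mol⁻¹ min⁻¹)

In teal, substrate went in for 16.0 h while enzyme fell by its pairwise step to spent catalyst, with a first half-life of 4.39 h, shorter than the dosing; by that step alone, enzyme stood at 0.861 µM when dosing stopped. Teal's end values of 62.0% target and 37.2% side product then read as a balance level of 26.8 mM, below Monday's and above Wednesday's 24.4 mM, and amber's outlet, with target held at its outlet value, reads 39.5 mM.

(Readings and results stem from a simulated flask for substances that don't exist; scatter was added.)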